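**Retrosynthetic overview**

1. Locants (cembrane-type): C1 = olefinic carbon bearing the isopropyl group, C2 = olefinic CH, C3/C4 = oxirane CH and C(CH3), C5–C7 = CH2, C8 = CH bearing C19H2OH, C9 = ketone, C10/C11 = CH2, C12 = CH(CH3), C13 = CH(OH), C14 = ketone; target = (1E,3S,4R,8S,12R,13S).
2. Enabling feature: the vinyl oxirane C1=C2–C3(O)–C4 next to the C14 ketone is a masked (1E,3Z)-2,4-dienone. At that oxidation level C2–C3 is the central sp2–sp2 bond of the dienone, which a Heck reaction forms between a (Z)-alkenyl iodide at C3 and the CH2 terminus (C2) of an α-isopropyl vinyl ketone. The C14 carbonyl directs the carbopalladation and later shields C1=C2 from the epoxidising agent.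
3. Ring order: first the 14-membered carbocycle (Heck closure of C2–C3 in an acyclic iodo-enone), second the oxirane (catalyst-controlled epoxidation of C3=C4); then C9 carbinol to ketone and desilylation.
4. Acyclic assembly: C14–C1 by Weinreb ketone synthesis with an alkenyl Grignard reagent; C8–C9 by Evans syn aldol (sets C8; the imide carbonyl becomes C19H2OH); C13–O by Evans enolate hydroxylation.
5. Building blocks: (R)-citronellic acid (C9–C14 with the C12 stereocentre); a 5-bromopentyl silyl ether plus propyne (C19, C8–C3; Z-iodoalkene by carbocupration); 2-bromo-3-methylbut-1-ene (C2, C1, isopropyl).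

Key step: step 14

Remark: the oxirane in the SMILES carries the ring bonds to C2 and C5 on the same face (3S,4R), so the epoxidation substrate must be the Z-configured C3=C4 olefin; this reading is used throughout.

**Route**

Step 1
Reactants: 1 (R)-citronellic acid; 2 (S)-4-benzyl-1,3-oxazolidin-2-one
Product: 4 (4S)-4-benzyl-3-[(3R)-3,7-dimethyloct-6-enoyl]-1,3-oxazolidin-2-one, via mixed pivalic anhydride 3 (not isolated)
Conditions: t-BuCOCl, Et3N, THF, −20 °C; then LiCl, 2, −20 °C → rt
Reagents that add atoms: none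
Why: N-acylation of the LiCl-activated oxazolidinone through the mixed anhydride is the standard way to install the Evans auxiliary and leaves the chiral-pool C12 stereocentre untouched.

Step 2
Reactants: 4 citronelloyl oxazolidinone
Product: 6 (4S)-4-benzyl-3-[(2S,3R)-2-hydroxy-3,7-dimethyloct-6-enoyl]-1,3-oxazolidin-2-one, via sodium Z-enolate 5 (not isolated)
Conditions: NaN(SiMe3)2, THF, −78 °C; 2-(phenylsulfonyl)-3-phenyloxaziridine, −78 °C; AcOH quench
Reagents that add atoms: 2-(phenylsulfonyl)-3-phenyloxaziridine (Davis oxaziridine), O=S(=O)(c1ccccc1)N1OC1c1ccccc1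
Why: Evans enolate hydroxylation: the chelated sodium Z-enolate is oxidised by the Davis oxaziridine on the face opposite the benzyl group, which should set C13 as S (syn to the C12 methyl) under auxiliary control.

Step 3
Reactants: 6 α-hydroxy imide
Product: 7 (2S,3R)-2-hydroxy-N-methoxy-N,3,7-trimethyloct-6-enamide
Conditions: MeNHOMe·HCl, AlMe3, CH2Cl2, −10 °C → rt; 0.5 M HCl work-up
Reagents that add atoms: N,O-dimethylhydroxylamine hydrochloride, CNOC.Cl
Why: Aluminium-amide transamination to the Weinreb amide is fastest on imides with a free α-hydroxyl (an aluminium alkoxide chelate directs attack to the exocyclic carbonyl) and should release the auxiliary without epimerising C13.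

Step 4
Reactants: 7 α-hydroxy Weinreb amide
Product: 8 (2S,3R)-N-methoxy-N,3,7-trimethyl-2-(triethylsilyloxy)oct-6-enamide
Conditions: Et3SiCl, imidazole, DMF, 0 °C → rt
Reagents that add atoms: chlorotriethylsilane, CC[Si](Cl)(CC)CC
Why: Routine silylation of a secondary alcohol; the triethylsilyl ether masks C13–OH until the last step and blocks α-ketol chemistry once C14 is a ketone.

Step 5
Reactants: 8 silylated Weinreb amide
Product: 10 (2S,3R)-N-methoxy-N,3-dimethyl-6-oxo-2-(triethylsilyloxy)hexanamide, via secondary ozonide 9 (not isolated)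
Conditions: O3, CH2Cl2, −78 °C; then PPh3, −78 °C → rt
Reagents that add atoms: ozone, [O-][O+]=O
Why: Ozonolysis with reductive work-up cleaves the only C=C bond (the trisubstituted citronellyl olefin) to the C9 aldehyde, while the Weinreb amide and the silyl ether are inert.

Step 6
Reactants: 11 (5-bromopentyloxy)(tert-butyl)dimethylsilane; 12 propyne
Product: 16 (Z)-tert-butyl[(7-iodo-6-methylhept-6-en-1-yl)oxy]dimethylsilane, via Grignard reagent 13 (not isolated), via alkylcopper 14 (not isolated), via Z-alkenylcopper 15 (not isolated)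
Conditions: Mg, Et2O; CuBr·SMe2, Et2O/Me2S, −45 °C; 12, −25 °C; then I2, THF, −50 → 0 °C
Reagents that add atoms: iodine, II
Why: Normant carbocupration: syn addition of the primary alkylcopper across propyne (alkyl to the internal carbon, copper to the terminus) followed by iodinolysis with retention should give only the Z-iodoalkene, which fixes the C3=C4 geometry (chain and iodine cis).

Step 7
Reactants: 16 silyl ether of the Z-iodoalkenol
Product: 17 (Z)-7-iodo-6-methylhept-6-en-1-ol
Conditions: Bu4NF, THF, 0 °C → rt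
Reagents that add atoms: none
Why: Fluoride cleavage of a primary silyl ether is routine and does not touch the alkenyl iodide.

Step 8
Reactants: 17 Z-iodoalkenol
Product: 18 (Z)-7-iodo-6-methylhept-6-enoic acid
Conditions: TEMPO (cat.), PhI(OAc)2, MeCN/H2O, rt
Reagents that add atoms: water, O
Why: Oxoammonium-mediated oxidation in aqueous acetonitrile takes the primary alcohol through the aldehyde hydrate to the acid and is compatible with the trisubstituted iodoalkene.

Step 9
Reactants: 18 Z-iodoalkenoic acid; 19 (R)-4-benzyl-1,3-oxazolidin-2-one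
Product: 21 (4R)-4-benzyl-3-[(Z)-7-iodo-6-methylhept-6-enoyl]-1,3-oxazolidin-2-one, via mixed pivalic anhydride 20 (not isolated)
Conditions: t-BuCOCl, Et3N, THF, −20 °C; then LiCl, 19, −20 °C → rt
Reagents that add atoms: none
Why: Same mixed-anhydride acylation as step 1; the R-configured auxiliary is chosen so that the aldol of step 10 delivers the C8 configuration of the target.

Step 10
Reactants: 21 iodoalkenoyl oxazolidinone; 10 aldehyde
Product: 23 (4R)-4-benzyl-3-[(2R,3S,6R,7S)-3-hydroxy-2-[(Z)-5-iodo-4-methylpent-4-en-1-yl]-8-[methoxy(methyl)amino]-6-methyl-8-oxo-7-(triethylsilyloxy)octanoyl]-1,3-oxazolidin-2-one, via dibutylboron Z-enolate 22 (not isolated)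
Conditions: Bu2BOTf, i-Pr2NEt, CH2Cl2, −78 → 0 °C; 10, −78 → 0 °C; pH 7 buffer, MeOH, H2O2, 0 °C
Reagents that add atoms: none
Why: Evans syn aldol: the boron Z-enolate reacts through a Zimmerman–Traxler chair with the auxiliary dipole opposed, which should set C8 (R in 23, S once the imide carbonyl has become C19H2OH) and the temporary C9 carbinol (S) under auxiliary control, the remote C12/C13 centres of the aldehyde having no say.

Step 11
Reactants: 23 aldol adduct
Product: 24 (2S,3R,6S,7S,11Z)-6-hydroxy-7-(hydroxymethyl)-12-iodo-N-methoxy-N,3,11-trimethyl-2-(triethylsilyloxy)dodec-11-enamide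
Conditions: NaBH4, THF/H2O (4:1), 0 °C → rt
Reagents that add atoms: none
Why: NaBH4 in aqueous THF reduces the activated N-acyl oxazolidinone to the primary C19 alcohol and frees the auxiliary, whereas the Weinreb amide is inert to NaBH4 and keeps C14 at the acyl level.

Step 12
Reactants: 24 diol
Product: 25 (2S,3R,6S,7S,11Z)-6-hydroxy-12-iodo-N-methoxy-N,3,11-trimethyl-2-(triethylsilyloxy)-7-[(triethylsilyloxy)methyl]dodec-11-enamide
Conditions: Et3SiCl (1.05 equiv), imidazole, CH2Cl2, −78 → −30 °C
Reagents that add atoms: chlorotriethylsilane, CC[Si](Cl)(CC)CC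
Why: Kinetically selective silylation of the primary C19 hydroxyl over the hindered secondary C9 hydroxyl, which stays free as the future ketone.

Step 13
Reactants: 25 Weinreb amide; 26 2-bromo-3-methylbut-1-ene
Product: 28 (4S,5R,8S,9S,13Z)-8-hydroxy-14-iodo-5,13-dimethyl-2-(propan-2-yl)-4-(triethylsilyloxy)-9-[(triethylsilyloxy)methyl]tetradeca-1,13-dien-3-one, via alkenyl Grignard reagent 27 (not isolated)
Conditions: 26, Mg, THF; then 25, THF, 0 °C → rt (excess 27); inverse quench into cold aq. NH4Cl
Reagents that add atoms: none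
Why: Weinreb ketone synthesis: after one equivalent of the Grignard reagent is spent on the C9 hydroxyl, a single addition gives a stable magnesium chelate that releases the α-isopropyl enone only on work-up, and an alkenyl iodide does not exchange with a Grignard reagent at this temperature.

Step 14
Reactants: 28 acyclic iodo-enone
Product: 29 (2E,4Z,9S,10S,13R,14S)-10-hydroxy-5,13-dimethyl-2-(propan-2-yl)-14-(triethylsilyloxy)-9-[(triethylsilyloxy)methyl]cyclotetradeca-2,4-dien-1-one
Conditions: Pd(OAc)2 (0.2 equiv), Bu4NCl, NaHCO3, DMF, 2 mM (slow addition of 28), 70 °C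
Reagents that add atoms: none
Why: Zerovalent palladium (formed in situ from Pd(OAc)2) inserts into the C3–I bond with retention, the alkenylpalladium adds syn across the enone C1=C2 with C3 bonding to the unsubstituted C2 terminus and palladium to C1, and syn β-hydride elimination of a C2–H creates the C1=C2 double bond while NaHCO3 regenerates the catalyst. The closest known reaction type is the macrocyclising intramolecular Heck reaction of alkenyl iodides with vinyl ketones and acrylates under ligand-free phase-transfer conditions, applied here to an α-branched enone. The 14-membered carbocycle closes in the 14-endo-trig mode; no stereocentre is created, but both olefin geometries of the (1E,3Z)-dienone are fixed, 3Z by stereoretentive oxidative addition and insertion of the Z-iodide and 1E because elimination passes through the rotamer with C3 anti to the C14 acyl group, which is also the more stable conjugated isomer. The step needs regioselective insertion (secured by the polarisation of the enone by C14=O and the unhindered CH2 terminus), elimination toward C2 and not toward the isopropyl methine (the C2 hydrogens are activated by the adjacent C3=C4 and lead to the fully conjugated dienone), and ring closure over oligomerisation (high dilution). The α-silyloxy ketone, the free C9 hydroxyl and both silyl ethers should be inert to the weak base.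

Step 15
Reactants: 29 macrocyclic (1E,3Z)-dienone
Product: 30 (1E,3S,4R,8S,9S,12R,13S)-3,4-epoxy-9-hydroxy-13,19-bis(triethylsilyloxy)cembr-1-en-14-one (locants of the overview)
Conditions: L-fructose-derived Shi ketone (0.5 equiv), KHSO5 (as Oxone), K2CO3, Bu4NHSO4, MeCN/CH2(OMe)2, aq. Na2B4O7 buffer (pH 10.5), 0 °C
Reagents that add atoms: potassium peroxymonosulfate (the oxidant in Oxone), [K+].[O-]S(=O)(=O)OO
Why: Shi asymmetric epoxidation: the chiral dioxirane attacks only the electron-rich distal C3=C4 (C1=C2 is deactivated by C14=O) through the spiro transition state with C3–H next to the catalyst's spiro ketal, so that the enantiomer of the usual D-fructose ketone should deliver oxygen to the face giving 3S,4R, and syn transfer turns the Z olefin into the oxirane with C2 and C5 cis.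

Step 16
Reactants: 30 epoxy alcohol
Product: 31 (1E,3S,4R,8S,12R,13S)-3,4-epoxy-13,19-bis(triethylsilyloxy)cembr-1-ene-9,14-dione
Conditions: Dess–Martin periodinane, NaHCO3, CH2Cl2, 0 °C → rt
Reagents that add atoms: none
Why: Dess–Martin oxidation of the only free hydroxyl (C9) under bicarbonate buffering is neutral enough to spare the vinyl oxirane and the now epimerisable C8 centre.

Step 17
Reactants: 31 bis-silyl diketone
Product: 32 (1E,3S,4R,8S,12R,13S)-3,4-epoxy-13,19-dihydroxycembr-1-ene-9,14-dione (CNP0110598.2)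
Conditions: HF·pyridine, excess pyridine, THF, 0 °C
Reagents that add atoms: none
Why: Pyridine-buffered HF cleaves a primary and a secondary triethylsilyl ether under near-neutral conditions that should leave the vinyl oxirane, the α-ketol and the β-hydroxy ketone intact.

**Compound list**

1 | (R)-citronellic acid, (3R)-3,7-dimethyloct-6-enoic acid | C[C@H](CCC=C(C)C)CC(=O)O | starting material
2 | (S)-4-benzyl-1,3-oxazolidin-2-one | O=C1N[C@@H](Cc2ccccc2)CO1 | starting material
3 | (3R)-3,7-dimethyloct-6-enoic pivalic anhydride | C[C@H](CCC=C(C)C)CC(=O)OC(=O)C(C)(C)C | intermediate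
4 | (4S)-4-benzyl-3-[(3R)-3,7-dimethyloct-6-enoyl]-1,3-oxazolidin-2-one | C[C@H](CCC=C(C)C)CC(=O)N1C(=O)OC[C@@H]1Cc1ccccc1 | intermediate
5 | sodium (1Z,3R)-1-[(4S)-4-benzyl-2-oxo-1,3-oxazolidin-3-yl]-3,7-dimethylocta-1,6-dien-1-olate | [Na+].[O-]/C(=C\[C@H](C)CCC=C(C)C)N1C(=O)OC[C@@H]1Cc1ccccc1 | intermediate
6 | (4S)-4-benzyl-3-[(2S,3R)-2-hydroxy-3,7-dimethyloct-6-enoyl]-1,3-oxazolidin-2-one | C[C@H](CCC=C(C)C)[C@H](O)C(=O)N1C(=O)OC[C@@H]1Cc1ccccc1 | intermediate
7 | (2S,3R)-2-hydroxy-N-methoxy-N,3,7-trimethyloct-6-enamide | C[C@H](CCC=C(C)C)[C@H](O)C(=O)N(C)OC | intermediate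
8 | (2S,3R)-N-methoxy-N,3,7-trimethyl-2-(triethylsilyloxy)oct-6-enamide | C[C@H](CCC=C(C)C)[C@H](O[Si](CC)(CC)CC)C(=O)N(C)OC | intermediate
9 | (2S,3R)-5-(5,5-dimethyl-1,2,4-trioxolan-3-yl)-N-methoxy-N,3-dimethyl-2-(triethylsilyloxy)pentanamide (both epimers at the trioxolane carbon) | C[C@H](CCC1OOC(C)(C)O1)[C@H](O[Si](CC)(CC)CC)C(=O)N(C)OC | intermediate
10 | (2S,3R)-N-methoxy-N,3-dimethyl-6-oxo-2-(triethylsilyloxy)hexanamide | C[C@H](CCC=O)[C@H](O[Si](CC)(CC)CC)C(=O)N(C)OC | intermediate
11 | (5-bromopentyloxy)(tert-butyl)dimethylsilane | BrCCCCCO[Si](C)(C)C(C)(C)C | starting material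
12 | propyne | CC#C | starting material
13 | [5-(tert-butyldimethylsilyloxy)pentyl]magnesium bromide | Br[Mg]CCCCCO[Si](C)(C)C(C)(C)C | intermediate
14 | [5-(tert-butyldimethylsilyloxy)pentyl]copper | [Cu]CCCCCO[Si](C)(C)C(C)(C)C | intermediate
15 | (Z)-[7-(tert-butyldimethylsilyloxy)-2-methylhept-1-en-1-yl]copper | [Cu]/C=C(/C)CCCCCO[Si](C)(C)C(C)(C)C | intermediate
16 | (Z)-tert-butyl[(7-iodo-6-methylhept-6-en-1-yl)oxy]dimethylsilane | I/C=C(/C)CCCCCO[Si](C)(C)C(C)(C)C | intermediate
17 | (Z)-7-iodo-6-methylhept-6-en-1-ol | I/C=C(/C)CCCCCO | intermediate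
18 | (Z)-7-iodo-6-methylhept-6-enoic acid | I/C=C(/C)CCCCC(=O)O | intermediate
19 | (R)-4-benzyl-1,3-oxazolidin-2-one | O=C1N[C@H](Cc2ccccc2)CO1 | starting material
20 | (Z)-7-iodo-6-methylhept-6-enoic pivalic anhydride | I/C=C(/C)CCCCC(=O)OC(=O)C(C)(C)C | intermediate
21 | (4R)-4-benzyl-3-[(Z)-7-iodo-6-methylhept-6-enoyl]-1,3-oxazolidin-2-one | I/C=C(/C)CCCCC(=O)N1C(=O)OC[C@H]1Cc1ccccc1 | intermediate
22 | (4R)-4-benzyl-3-[(1Z,6Z)-1-(dibutylboranyloxy)-7-iodo-6-methylhepta-1,6-dien-1-yl]-1,3-oxazolidin-2-one | CCCCB(CCCC)O/C(=C\CCC/C(C)=C\I)N1C(=O)OC[C@H]1Cc1ccccc1 | intermediate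
23 | (4R)-4-benzyl-3-[(2R,3S,6R,7S)-3-hydroxy-2-[(Z)-5-iodo-4-methylpent-4-en-1-yl]-8-[methoxy(methyl)amino]-6-methyl-8-oxo-7-(triethylsilyloxy)octanoyl]-1,3-oxazolidin-2-one | O=C(N1C(=O)OC[C@H]1Cc1ccccc1)[C@H](CCC/C(C)=C\I)[C@@H](O)CC[C@@H](C)[C@H](O[Si](CC)(CC)CC)C(=O)N(C)OC | intermediate
24 | (2S,3R,6S,7S,11Z)-6-hydroxy-7-(hydroxymethyl)-12-iodo-N-methoxy-N,3,11-trimethyl-2-(triethylsilyloxy)dodec-11-enamide | OC[C@H](CCC/C(C)=C\I)[C@@H](O)CC[C@@H](C)[C@H](O[Si](CC)(CC)CC)C(=O)N(C)OC | intermediate
25 | (2S,3R,6S,7S,11Z)-6-hydroxy-12-iodo-N-methoxy-N,3,11-trimethyl-2-(triethylsilyloxy)-7-[(triethylsilyloxy)methyl]dodec-11-enamide | CC[Si](CC)(CC)OC[C@H](CCC/C(C)=C\I)[C@@H](O)CC[C@@H](C)[C@H](O[Si](CC)(CC)CC)C(=O)N(C)OC | intermediate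
26 | 2-bromo-3-methylbut-1-ene | C=C(Br)C(C)C | starting material
27 | (3-methylbut-1-en-2-yl)magnesium bromide | C=C([Mg]Br)C(C)C | intermediate
28 | (4S,5R,8S,9S,13Z)-8-hydroxy-14-iodo-5,13-dimethyl-2-(propan-2-yl)-4-(triethylsilyloxy)-9-[(triethylsilyloxy)methyl]tetradeca-1,13-dien-3-one | CC[Si](CC)(CC)OC[C@H](CCC/C(C)=C\I)[C@@H](O)CC[C@@H](C)[C@H](O[Si](CC)(CC)CC)C(=O)C(=C)C(C)C | intermediate
29 | (2E,4Z,9S,10S,13R,14S)-10-hydroxy-5,13-dimethyl-2-(propan-2-yl)-14-(triethylsilyloxy)-9-[(triethylsilyloxy)methyl]cyclotetradeca-2,4-dien-1-one | CC(C)/C1=C\C=C(\C)CCC[C@@H](CO[Si](CC)(CC)CC)[C@@H](O)CC[C@@H](C)[C@H](O[Si](CC)(CC)CC)C1=O | intermediate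
30 | (1E,3S,4R,8S,9S,12R,13S)-3,4-epoxy-9-hydroxy-13,19-bis(triethylsilyloxy)cembr-1-en-14-one | CC(C)/C1=C\[C@@H]2O[C@]2(C)CCC[C@@H](CO[Si](CC)(CC)CC)[C@@H](O)CC[C@@H](C)[C@H](O[Si](CC)(CC)CC)C1=O | intermediate
31 | (1E,3S,4R,8S,12R,13S)-3,4-epoxy-13,19-bis(triethylsilyloxy)cembr-1-ene-9,14-dione | CC(C)/C1=C\[C@@H]2O[C@]2(C)CCC[C@@H](CO[Si](CC)(CC)CC)C(=O)CC[C@@H](C)[C@H](O[Si](CC)(CC)CC)C1=O | intermediate
32 | (1E,3S,4R,8S,12R,13S)-3,4-epoxy-13,19-dihydroxycembr-1-ene-9,14-dione (CNP0110598.2) | CC(C)/C1=C\[C@@H]2O[C@]2(C)CCC[C@@H](CO)C(=O)CC[C@@H](C)[C@H](O)C1=O | target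

**Totals and risks**

Total step count: 17. Longest linear sequence: 13 steps (steps 1–5 and 10–17).

Step 14 (most likely to fail). What may go wrong: slow carbopalladation of the α-branched enone with proto-deiodination and oligomerisation taking over, β-hydride elimination toward the isopropyl methine, or erosion of the 1E geometry by palladium hydride re-addition. Fallback, which postpones the isopropyl group so that the ring closes onto an unsubstituted vinyl ketone: it sets out from compound 25. CH2=CHMgBr (THF, 0 °C) should give the vinyl ketone F1. The same Heck conditions (Pd(OAc)2, Bu4NCl, NaHCO3, DMF, high dilution, 70 °C) should then close the ring onto this monosubstituted acceptor, where only C2 hydrogens can be eliminated, and give the isopropyl-free macrocyclic dienone F2. α-Iodination (I2, pyridine, CH2Cl2, rt) should give the α-iodo dienone F3 with iodine cis to C3. Negishi coupling with i-PrZnBr (Pd(OAc)2, CPhos, THF, rt) should replace iodine by isopropyl with retention, and the fallback comes back to the route at compound 29.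

Step 15. What may go wrong: poor facial selectivity, because the conformational bias of the macrocycle can override catalyst control on a Z-trisubstituted olefin and deliver oxygen to the wrong face of C3=C4. Fallback, which builds the oxirane in two steps with inverted facial logic: it sets out from compound 29. NBS in THF/H2O (0 °C) should give the bromohydrin F4 (bromonium ion on the exposed face, water opening at the more substituted C4). K2CO3 in MeOH (0 °C) should then close the ring by displacement of bromide at C3 by the C4 alkoxide. This places the oxirane oxygen on the face opposite to the one the electrophile attacked, and the fallback comes back to the route at compound 30.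

Step 17. What may go wrong: opening of the vinyl oxirane by HF, or β-elimination and retro-aldol cleavage at the unveiled β-hydroxy ketone during desilylation. Fallback, which removes the silyl groups before the oxirane exists: it sets out from compound 29. Dess–Martin periodinane (NaHCO3, CH2Cl2) should give the bis-silyl dienedione F5. HF·pyridine (pyridine, THF, 0 °C) should then free both hydroxyls on a molecule that has no oxirane and give the dienone diol F6. The Shi epoxidation of step 15, run as the last step on F6, comes back to the route at compound 32.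

**Further compounds**

F1 | step 14 | (4S,5R,8S,9S,13Z)-8-hydroxy-14-iodo-5,13-dimethyl-4-(triethylsilyloxy)-9-[(triethylsilyloxy)methyl]tetradeca-1,13-dien-3-one | CC[Si](CC)(CC)OC[C@H](CCC/C(C)=C\I)[C@@H](O)CC[C@@H](C)[C@H](O[Si](CC)(CC)CC)C(=O)C=C
F2 | step 14 | (2E,4Z,9S,10S,13R,14S)-10-hydroxy-5,13-dimethyl-14-(triethylsilyloxy)-9-[(triethylsilyloxy)methyl]cyclotetradeca-2,4-dien-1-one | O=C1/C=C/C=C(/C)CCC[C@@H](CO[Si](CC)(CC)CC)[C@@H](O)CC[C@@H](C)[C@@H]1O[Si](CC)(CC)CC
F3 | step 14 | (2Z,4Z,9S,10S,13R,14S)-10-hydroxy-2-iodo-5,13-dimethyl-14-(triethylsilyloxy)-9-[(triethylsilyloxy)methyl]cyclotetradeca-2,4-dien-1-one | O=C1/C(I)=C/C=C(/C)CCC[C@@H](CO[Si](CC)(CC)CC)[C@@H](O)CC[C@@H](C)[C@@H]1O[Si](CC)(CC)CC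
F4 | step 15 | (1E,3R,4R,8S,9S,12R,13S)-3-bromo-4,9-dihydroxy-13,19-bis(triethylsilyloxy)cembr-1-en-14-one | CC(C)/C1=C\[C@@H](Br)[C@](C)(O)CCC[C@@H](CO[Si](CC)(CC)CC)[C@@H](O)CC[C@@H](C)[C@H](O[Si](CC)(CC)CC)C1=O
F5 | step 17 | (1E,3Z,8S,12R,13S)-13,19-bis(triethylsilyloxy)cembra-1,3-diene-9,14-dione | CC(C)/C1=C\C=C(\C)CCC[C@@H](CO[Si](CC)(CC)CC)C(=O)CC[C@@H](C)[C@H](O[Si](CC)(CC)CC)C1=O
F6 | step 17 | (1E,3Z,8S,12R,13S)-13,19-dihydroxycembra-1,3-diene-9,14-dione | CC(C)/C1=C\C=C(\C)CCC[C@@H](CO)C(=O)CC[C@@H](C)[C@H](O)C1=O
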